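All runs were generated by integration on assumed constants; scatter was added.

At 6.0 h we read E in four set-ups with the same charge of Z, D and J. Two earlier closed flasks, larch and birch, are what we have to go on.

all flasks: Z 0.020 M

| flask | D | J | remark | time |
|---|---|---|---|---|
| larch | 0.060 M | 11 µM | run made earlier |  |
| birch | 0.060 M | 16 µM | run made earlier |  |
| spring | 0.0600 M | 11 µM | a single well-mixed tank run continuously and read at steady state, 6.0 h in it on average |  |
| winter | 0.0600 M (fed, over 4.80 h) | 11 µM | all but D at the start; D goes in evenly over 4.80 h, the run ends at 6.0 h | 6.0 h |
| dawn | 0.0600 M | 11 µM | everything together in a closed stirred flask, run for 6.0 h | 6.0 h |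
| noon | 0.0600 M | 11 µM | plug flow through a tube for 6.0 h, no back-mixing | 6.0 h |

- larch (time / h: E / %, Z / %): 0.667: 3, 95; 1.33: 7, 98; 2.00: 8, 91; 3.00: 13, 87; 4.00: 14, 82
- birch (time / min: E / %, Z / %): 6.00: 0, 100; 10.0: 2, 99; 20.0: 0, 94; 40.0: 4, 99; 80.0: 9, 95

(standard deviation of a reading: 1.5 percentage points)

- the stated concentrations are those of everything mixed, before any reaction; amounts are the same in each set-up
- the earlier runs were read with a standard deviation of 1.5 percentage points
- the feed brings no volume worth counting
- the earlier runs were made in a closed, stirred flask

- the set-up with the highest amount of E at the outlet or at the end, in percent of the Z put in ("none" if the first two lie within 2 percentage points) (spring / winter / dawn / noon / none)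
- amount of E at the outlet or at the end, in percent of the Z put in, spring
- amount of E at the outlet or at the end, in percent of the Z put in, winter
- amount of E at the outlet or at the end, in percent of the Z put in, dawn
- amount of E at the outlet or at the end, in percent of the Z put in, noon

One thing in larch looks wrong at first. At 4.00 h it holds 255 times as much E as J, though J was charged at 0.0550% of Z. The numbers go together if J comes back after each E, so we count turnovers.

Summed E over summed reading time gives 74.4 h⁻¹ in larch; this reading is the turnover frequency T, the E formed per J charged per hour. Birch reads 72.1 h⁻¹, close to larch, so E follows J within the scatter. But Z in larch is still at 82%, and D stood at 0.060 M in both runs, so neither dependence has been tested.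

We therefore set the zero of our scale at the case where the vessel makes no difference. With T flat, zero order in Z and D, the four set-ups reach 24.6%.

The forecast sits lower than this zero, with 19.5% for spring, 15% for winter, 22% for dawn and 22% for noon, and it names best none, saying “Dawn and noon tie, so best is none”.

The flask gives 17.8% for spring, 17.3% for winter, 19.6% for dawn and 19.6% for noon, so best is none.

    X ⇌ Q (K = 3.00, k = 609 h⁻¹)
    D + L → X (k = 13900 L mol⁻¹ h⁻¹)
    Z + J → L (k = 94200 L mol⁻¹ h⁻¹)
    Z + E → G (k = 3.12 L mol⁻¹ h⁻¹)
    Q → J + E (k = 122 h⁻¹)

Dawn's E stands 5.0 percentage points below the zero, and dawn also holds 6.42% G, where each G counts as two and took up one E. Adding half of G back to E gives T = 69.3 h⁻¹, against 74.4 h⁻¹ read from larch. The same flask read at 15 h has a flat-T zero of 61.4%. It shows 43.7% E and 24.3% G, which makes T = 67.7 h⁻¹, with its Z down to 32%.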